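**Strategy.** The carbocycle is cut at C6–C7 and C5–C4a (isochromene numbering), which removes the C5–C6 (ClC–C=O) unit. The remaining pyran ring with its C8 acyl arm is recast as a furo[3,2-c]pyrylium-3-olate, in which the pyranone oxygen on C4a is tied to C7: a cyclic carbonyl ylide whose termini are C7 and C4a. One cycloaddition with chloroketene diethyl acetal stitches C5–C6 across these termini and creates the C7 stereocenter. Strain-driven opening of the oxygen bridge then leaves that oxygen on C7 as the tertiary hydroxyl and C5=C4a in place. The ylide precursor is a 3-(2-hydroxypropanoyl)-4-pyranone carrying the dienyl chain, built from an acylketene and an enaminone. Propanoylation completes the target.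

Key step: step 9

Remark: the carbinol carbon of 7, 8, 9, 11 and 12 is used racemic on purpose, because it becomes the planar ylide carbon in step 9; 11 and 12 are therefore carried as epimer mixtures at that carbon.

**Step 1**
Reactants: 1 (S)-2-methylbutan-1-ol
Product: 3 (2E,4S)-2,4-dimethylhex-2-enal, via (S)-2-methylbutanal 2 (not isolated)
Conditions: TEMPO (cat.), KBr (cat.), NaOCl, NaHCO3, toluene/H2O, 0 °C; dried organic layer, then Ph3P=C(Me)CHO, 80 °C
Reagents that add atoms: 2-(triphenylphosphoranylidene)propanal, CC(C=O)=P(c1ccccc1)(c1ccccc1)c1ccccc1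
Why: Nitroxyl-catalysed hypochlorite oxidation (Anelli oxidation) should give the aldehyde without epimerising the chiral-pool stereocenter, and the stabilised formyl ylide should then give the E-trisubstituted enal in a Wittig reaction, the side-chain stereocenter being carried over unchanged from 1.

**Step 2**
Reactants: 4 2,2,6-trimethyl-4H-1,3-dioxin-4-one
Product: 5 diethyl [(2,2-dimethyl-4-oxo-4H-1,3-dioxin-6-yl)methyl]phosphonate
Conditions: LiN(i-Pr)2 (2.1 equiv), THF, −78 °C; ClP(O)(OEt)2, −78 → 0 °C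
Reagents that add atoms: diethyl chlorophosphate, CCOP(=O)(Cl)OCC
Why: γ-Deprotonation of the vinylogous ester gives the cross-conjugated dienolate, which should be phosphorylated at the exocyclic carbon (dienolate C-phosphorylation), the second equivalent of base taking up the more acidic phosphonate product.

**Step 3**
Reactants: 5 diethyl [(2,2-dimethyl-4-oxo-4H-1,3-dioxin-6-yl)methyl]phosphonate; 3 (2E,4S)-2,4-dimethylhex-2-enal
Product: 6 6-[(1E,3E,5S)-3,5-dimethylhepta-1,3-dien-1-yl]-2,2-dimethyl-4H-1,3-dioxin-4-one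
Conditions: NaH, THF, 0 °C; then 3, 0 °C → rt
Reagents that add atoms: none
Why: Horner–Wadsworth–Emmons olefination with the stabilised vinylogous phosphonate anion should give the new disubstituted alkene as the E isomer, and the weakly basic preformed anion should leave the γ-stereocenter of 3 untouched.

**Step 4**
Reactants: 7 3-hydroxybutan-2-one (racemic)
Product: 8 3-[(tert-butyldimethylsilyl)oxy]butan-2-one (racemic)
Conditions: TBSCl, imidazole, CH2Cl2, rt
Reagents that add atoms: tert-butyldimethylsilyl chloride, CC(C)(C)[Si](C)(C)Cl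
Why: Standard silylation of the secondary alcohol masks the hydroxyl against the formamide acetal of step 5 and the acylketene of step 6.

**Step 5**
Reactants: 8 3-[(tert-butyldimethylsilyl)oxy]butan-2-one
Product: 9 (1E)-4-[(tert-butyldimethylsilyl)oxy]-1-(dimethylamino)pent-1-en-3-one (racemic)
Conditions: Me2NCH(OMe)2, neat, 100 °C
Reagents that add atoms: N,N-dimethylformamide dimethyl acetal, COC(OC)N(C)C
Why: Condensation with the formamide acetal (enaminone formation) should occur only at the methyl group, since the silyloxy-bearing carbon has a single hydrogen and cannot lose two molecules of methanol.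

**Step 6**
Reactants: 6 6-[(1E,3E,5S)-3,5-dimethylhepta-1,3-dien-1-yl]-2,2-dimethyl-4H-1,3-dioxin-4-one; 9 (1E)-4-[(tert-butyldimethylsilyl)oxy]-1-(dimethylamino)pent-1-en-3-one
Product: 11 3-{2-[(tert-butyldimethylsilyl)oxy]propanoyl}-6-[(1E,3E,5S)-3,5-dimethylhepta-1,3-dien-1-yl]-4H-pyran-4-one, via dienoylketene 10 (not isolated)
Conditions: toluene, 110 °C, slow N2 sweep, 9 in excess
Reagents that add atoms: none
Why: Thermal retro-hetero-Diels–Alder loss of acetone from 6 gives acylketene 10, which should be intercepted at its ketene carbon by the nucleophilic α-carbon of enaminone 9, after which 6-endo attack of the acyl oxygen on the iminium carbon and loss of dimethylamine close the γ-pyranone (acylketene–enaminone [4+2] annulation).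

**Step 7**
Reactants: 11 3-{2-[(tert-butyldimethylsilyl)oxy]propanoyl}-6-[(1E,3E,5S)-3,5-dimethylhepta-1,3-dien-1-yl]-4H-pyran-4-one
Product: 12 3-(2-hydroxypropanoyl)-6-[(1E,3E,5S)-3,5-dimethylhepta-1,3-dien-1-yl]-4H-pyran-4-one
Conditions: HF·pyridine, THF/pyridine, 0 °C → rt
Reagents that add atoms: none
Why: Fluoride-mediated desilylation under buffered acidic conditions should free the α-hydroxy ketone without exposing the base-sensitive 3-acylpyranone to nucleophiles.

**Step 8**
Reactants: 13 2,2-dichloro-1,1-diethoxyethane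
Product: 14 2-chloro-1,1-diethoxyethene (chloroketene diethyl acetal)
Conditions: KOtBu, THF, 0 °C → rt; distillation
Reagents that add atoms: none
Why: E2 dehydrochlorination of the dichloroacetal by the hindered alkoxide should give the chloroketene acetal, the classical route to halogenated ketene acetals.

**Step 9**
Reactants: 12 3-(2-hydroxypropanoyl)-6-[(1E,3E,5S)-3,5-dimethylhepta-1,3-dien-1-yl]-4H-pyran-4-one; 14 2-chloro-1,1-diethoxyethene
Product: 20 (7R)-5-chloro-7-hydroxy-7-methyl-3-[(1E,3E,5S)-3,5-dimethylhepta-1,3-dien-1-yl]-6H-isochromene-6,8(7H)-dione, via triflate ester 15 (not isolated), via pyrylium triflate 16 (not isolated), via betaine 17 (not isolated), via cycloadduct 18 (not isolated), via diethyl ketal 19 (not isolated)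
Conditions: Tf2O, 2,6-di-tert-butyl-4-methylpyridine, CH2Cl2, −78 → −40 °C; slow transfer into 14 (excess), Eu(OTf)3/Ph-pybox (10 mol %), i-Pr2NEt, 4 Å MS, CH2Cl2, −40 °C; then 0.5 M aq. HCl, THF, 0 °C
Reagents that add atoms: water, O
Why: Proposed new method: triflation of the hydroxyl lets the pyranone carbonyl oxygen displace triflate at C7 (5-exo-tet), and deprotonation of the resulting 4-alkoxypyrylium 16 should give the 10π-aromatic betaine 17, a cyclic carbonyl ylide with C7 as its nucleophilic and C4a as its electrophilic terminus; the closest known reaction type is the 1,3-dipolar cycloaddition of mesoionic carbonyl ylides (isomünchnones, 2-benzopyrylium-4-olates) with vinyl ethers and ketene acetals, including its chiral lanthanide–pybox variant. The HOMO of ketene acetal 14 and the LUMO of 17 should pair the CHCl carbon with C4a and the acetal carbon with C7, so that the six-membered carbocycle closes in a suprafacial [4π+2π] cycloaddition as the oxygen-bridged adduct 18, forming C5–C4a and C6–C7 in the same event. Release of the bridge strain, pushed by the ring oxygen O2, should then break the C4a–O bond, C5 loses its proton, and acid hydrolysis of the diethyl ketal unveils the C6 ketone, so that the former pyranone oxygen ends as the C7 hydroxyl of 20. C7 is the only new stereocenter that survives, because C4a and C5 return to sp2, and it is set by the face of planar 17 that the europium–pybox complex bound at the C8 olate oxygen leaves open, the ligand antipode being chosen to give 7R. The step needs periselectivity for C7/C4a over closure through C1 or through the C8 oxygen, which the ring fusion secures because closure at C1 would demand a bridgehead C8a=C4a double bond and closure at oxygen gives only a reversible ortho ester. It also needs the ylide to be trapped before it dimerises and before cation 16 meets the ketene acetal, which slow inverse addition into base and excess 14 should secure.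

**Step 10**
Reactants: 20 (7R)-5-chloro-7-hydroxy-7-methyl-3-[(1E,3E,5S)-3,5-dimethylhepta-1,3-dien-1-yl]-6H-isochromene-6,8(7H)-dione
Product: 21 (7R)-5-chloro-3-[(1E,3E,5S)-3,5-dimethylhepta-1,3-dien-1-yl]-7-methyl-6,8-dioxo-7,8-dihydro-6H-isochromen-7-yl propanoate (Sclerketide B)
Conditions: (EtCO)2O, DMAP (cat.), Et3N, CH2Cl2, 0 °C → rt
Reagents that add atoms: propanoic anhydride, CCC(=O)OC(=O)CC
Why: DMAP-catalysed acylation (nucleophilic catalysis) should esterify the tertiary α-ketol, whose quaternary C7 has no pathway to epimerise under these conditions.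

**Compound list**

1 | (S)-2-methylbutan-1-ol | CC[C@H](C)CO | starting material
2 | (S)-2-methylbutanal | CC[C@H](C)C=O | intermediate
3 | (2E,4S)-2,4-dimethylhex-2-enal | CC[C@H](C)/C=C(C)/C=O | intermediate
4 | 2,2,6-trimethyl-4H-1,3-dioxin-4-one | CC1=CC(=O)OC(C)(C)O1 | starting material
5 | diethyl [(2,2-dimethyl-4-oxo-4H-1,3-dioxin-6-yl)methyl]phosphonate | CCOP(=O)(OCC)CC1=CC(=O)OC(C)(C)O1 | intermediate
6 | 6-[(1E,3E,5S)-3,5-dimethylhepta-1,3-dien-1-yl]-2,2-dimethyl-4H-1,3-dioxin-4-one | CC[C@H](C)/C=C(C)/C=C/C1=CC(=O)OC(C)(C)O1 | intermediate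
7 | 3-hydroxybutan-2-one (acetoin, racemic) | CC(O)C(C)=O | starting material
8 | 3-[(tert-butyldimethylsilyl)oxy]butan-2-one (racemic) | CC(O[Si](C)(C)C(C)(C)C)C(C)=O | intermediate
9 | (1E)-4-[(tert-butyldimethylsilyl)oxy]-1-(dimethylamino)pent-1-en-3-one (racemic) | CC(O[Si](C)(C)C(C)(C)C)C(=O)/C=C/N(C)C | intermediate
10 | (4E,6E,8S)-6,8-dimethyl-3-oxodeca-1,4,6-trien-1-one (dienoylketene) | CC[C@H](C)/C=C(C)/C=C/C(=O)C=C=O | intermediate
11 | 3-{2-[(tert-butyldimethylsilyl)oxy]propanoyl}-6-[(1E,3E,5S)-3,5-dimethylhepta-1,3-dien-1-yl]-4H-pyran-4-one (both epimers at the silyloxy carbon) | CC(O[Si](C)(C)C(C)(C)C)C(=O)C1=COC(/C=C/C(C)=C/[C@@H](C)CC)=CC1=O | intermediate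
12 | 3-(2-hydroxypropanoyl)-6-[(1E,3E,5S)-3,5-dimethylhepta-1,3-dien-1-yl]-4H-pyran-4-one (both epimers at the carbinol carbon) | CC(O)C(=O)C1=COC(/C=C/C(C)=C/[C@@H](C)CC)=CC1=O | intermediate
13 | 2,2-dichloro-1,1-diethoxyethane (dichloroacetaldehyde diethyl acetal) | CCOC(OCC)C(Cl)Cl | starting material
14 | 2-chloro-1,1-diethoxyethene (chloroketene diethyl acetal) | CCOC(OCC)=CCl | intermediate
15 | 1-{6-[(1E,3E,5S)-3,5-dimethylhepta-1,3-dien-1-yl]-4-oxo-4H-pyran-3-yl}-1-oxopropan-2-yl trifluoromethanesulfonate | CC(OS(=O)(=O)C(F)(F)F)C(=O)C1=COC(/C=C/C(C)=C/[C@@H](C)CC)=CC1=O | intermediate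
16 | 6-[(1E,3E,5S)-3,5-dimethylhepta-1,3-dien-1-yl]-2-methyl-3-oxo-2,3-dihydrofuro[3,2-c]pyran-5-ium trifluoromethanesulfonate | CC1OC2=C(C1=O)C=[O+]C(/C=C/C(C)=C/[C@@H](C)CC)=C2.[O-]S(=O)(=O)C(F)(F)F | intermediate
17 | 6-[(1E,3E,5S)-3,5-dimethylhepta-1,3-dien-1-yl]-2-methylfuro[3,2-c]pyran-5-ium-3-olate (mesoionic carbonyl ylide) | CC1=C([O-])C2=C(O1)C=C(/C=C/C(C)=C/[C@@H](C)CC)[O+]=C2 | intermediate
18 | 5-chloro-6,6-diethoxy-4a,7-epoxy-7-methyl-3-[(1E,3E,5S)-3,5-dimethylhepta-1,3-dien-1-yl]-4a,5,6,7-tetrahydro-8H-isochromen-8-one (oxygen bridge between C7 and C4a, C7 configured as in 20, C5 either epimer) | CCOC1(OCC)C(Cl)[C@@]23O[C@]1(C)C(=O)C2=COC(/C=C/C(C)=C/[C@@H](C)CC)=C3 | intermediate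
19 | (7R)-5-chloro-6,6-diethoxy-7-hydroxy-7-methyl-3-[(1E,3E,5S)-3,5-dimethylhepta-1,3-dien-1-yl]-6,7-dihydro-8H-isochromen-8-one | O[C@]1(C)C(=O)C2=COC(/C=C/C(C)=C/[C@@H](C)CC)=CC2=C(Cl)C1(OCC)OCC | intermediate
20 | (7R)-5-chloro-7-hydroxy-7-methyl-3-[(1E,3E,5S)-3,5-dimethylhepta-1,3-dien-1-yl]-6H-isochromene-6,8(7H)-dione | O[C@]1(C)C(=O)C2=COC(/C=C/C(C)=C/[C@@H](C)CC)=CC2=C(Cl)C1=O | intermediate
21 | (7R)-5-chloro-3-[(1E,3E,5S)-3,5-dimethylhepta-1,3-dien-1-yl]-7-methyl-6,8-dioxo-7,8-dihydro-6H-isochromen-7-yl propanoate (Sclerketide B) | CCC(=O)O[C@]1(C)C(=O)C2=COC(/C=C/C(C)=C/[C@@H](C)CC)=CC2=C(Cl)C1=O | target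

**Step count.** Total: 10 steps. Longest linear sequence: 6 steps (steps 1, 3, 6, 7, 9, 10).

**Steps most likely to fail**

Step 9 (Proposed new method). The ketene acetal may attack cation 16 at C1 before deprotonation, betaine 17 may dimerise, and the catalyst may discriminate the two faces of the planar ylide poorly. The fallback uses known chemistry, sets out from 3 and comes back at 20. Wittig homologation of 3 with Ph3P=CHCHO should give (2E,4E,6S)-4,6-dimethylocta-2,4-dienal F1. Seyferth–Gilbert homologation with dimethyl (1-diazo-2-oxopropyl)phosphonate and K2CO3 in MeOH then gives (3E,5E,7S)-5,7-dimethylnona-3,5-dien-1-yne F2. Vilsmeier formylation (POCl3, DMF) of commercial 5-bromo-2-methylbenzene-1,3-diol gives 6-bromo-2,4-dihydroxy-3-methylbenzaldehyde F3. Sonogashira coupling of F2 with F3 (Pd(PPh3)2Cl2, CuI, Et3N) gives 6-[(3E,5E,7S)-5,7-dimethylnona-3,5-dien-1-yn-1-yl]-2,4-dihydroxy-3-methylbenzaldehyde F4. Copper-mediated enantioselective oxidative dearomatization ([Cu(MeCN)4]PF6, the sparteine antipode that delivers the required configuration, O2, i-Pr2NEt, DMAP, CH2Cl2, −78 °C) gives (5S)-2-[(3E,5E,7S)-5,7-dimethylnona-3,5-dien-1-yn-1-yl]-4,5-dihydroxy-5-methyl-6-oxocyclohexa-1,3-diene-1-carbaldehyde F5. Buffer-mediated 6-endo cycloisomerization (KH2PO4/K2HPO4, MeCN) gives (7S)-7-hydroxy-7-methyl-3-[(1E,3E,5S)-3,5-dimethylhepta-1,3-dien-1-yl]-6H-isochromene-6,8(7H)-dione F6, which has the same spatial arrangement at C7 as 20 (the descriptor changes because C5 carries hydrogen). Chlorination at C5 with N-chlorosuccinimide gives 20.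

Step 6. The dienoylketene may oligomerise before the push–pull enaminone intercepts it, and liberated dimethylamine may reopen the pyranone. The fallback sets out from 9 and comes back at 11. Acetoacetylation of 9 with diketene at room temperature and cyclisation with loss of dimethylamine should give 3-{2-[(tert-butyldimethylsilyl)oxy]propanoyl}-6-methyl-4H-pyran-4-one F7. Vinylogous aldol addition of its 6-methyl group (LiN(SiMe3)2, THF, −78 °C) to enal 3 gives 3-{2-[(tert-butyldimethylsilyl)oxy]propanoyl}-6-[(3E,5S)-2-hydroxy-3,5-dimethylhept-3-en-1-yl]-4H-pyran-4-one F8. Mesylation and elimination (MsCl, Et3N; DBU) gives 11.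

Step 7. Once freed, the hydroxyl may add to C1 of the 3-acylpyranone and trigger ring transformation to a furanone before it is activated. The fallback sets out from 11 and comes back at 16. Direct conversion of the silyl ether with Ph3PBr2 (CH2Cl2, 0 °C) should give 3-(2-bromopropanoyl)-6-[(1E,3E,5S)-3,5-dimethylhepta-1,3-dien-1-yl]-4H-pyran-4-one F9, which is stored as a covalent halide. AgOTf in CH2Cl2 at −40 °C then ionises it to pyrylium triflate 16, and the route continues as in step 9.

**Further compounds**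

F1 | step 9 | (2E,4E,6S)-4,6-dimethylocta-2,4-dienal | CC[C@H](C)/C=C(C)/C=C/C=O
F2 | step 9 | (3E,5E,7S)-5,7-dimethylnona-3,5-dien-1-yne | CC[C@H](C)/C=C(C)/C=C/C#C
F3 | step 9 | 6-bromo-2,4-dihydroxy-3-methylbenzaldehyde | O=Cc1c(O)c(C)c(O)cc1Br
F4 | step 9 | 6-[(3E,5E,7S)-5,7-dimethylnona-3,5-dien-1-yn-1-yl]-2,4-dihydroxy-3-methylbenzaldehyde | O=Cc1c(O)c(C)c(O)cc1C#C/C=C/C(C)=C/[C@@H](C)CC
F5 | step 9 | (5S)-2-[(3E,5E,7S)-5,7-dimethylnona-3,5-dien-1-yn-1-yl]-4,5-dihydroxy-5-methyl-6-oxocyclohexa-1,3-diene-1-carbaldehyde | O[C@]1(C)C(=O)C(C=O)=C(C#C/C=C/C(C)=C/[C@@H](C)CC)C=C1O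
F6 | step 9 | (7S)-7-hydroxy-7-methyl-3-[(1E,3E,5S)-3,5-dimethylhepta-1,3-dien-1-yl]-6H-isochromene-6,8(7H)-dione | O[C@]1(C)C(=O)C2=COC(/C=C/C(C)=C/[C@@H](C)CC)=CC2=CC1=O
F7 | step 6 | 3-{2-[(tert-butyldimethylsilyl)oxy]propanoyl}-6-methyl-4H-pyran-4-one | CC(O[Si](C)(C)C(C)(C)C)C(=O)C1=COC(C)=CC1=O
F8 | step 6 | 3-{2-[(tert-butyldimethylsilyl)oxy]propanoyl}-6-[(3E,5S)-2-hydroxy-3,5-dimethylhept-3-en-1-yl]-4H-pyran-4-one | CC[C@H](C)/C=C(C)/C(O)CC1=CC(=O)C(C(=O)C(C)O[Si](C)(C)C(C)(C)C)=CO1
F9 | step 7 | 3-(2-bromopropanoyl)-6-[(1E,3E,5S)-3,5-dimethylhepta-1,3-dien-1-yl]-4H-pyran-4-one | CC(Br)C(=O)C1=COC(/C=C/C(C)=C/[C@@H](C)CC)=CC1=O
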